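The numbers are assumed.

In the first minutes of this flask the solution fills with starting material, and from then on I follow one rate, the rate at which isomer of the product is made.

    solid substrate ⇌ starting material, rate k1*(cs1 - [starting material]) while solid is left; crystals form when [starting material] > cs1 (cs1 = 20 mM, k1 = 0.0258 s⁻¹)
    starting material + starting material ⇌ target (K2 = 4.18 M⁻¹, k2 = 0.126 M⁻¹ s⁻¹)
    crystals ⇌ target, rate k3*(cs3 - [target]) while solid is left; crystals form when [target] > cs3 (cs3 = 22 mM, k3 = 0.0573 s⁻¹)
    target ⇌ isomer of the product (K4 = 12.5, k4 = 0.0108 s⁻¹)

solid substrate 0.058 M; time 4.0 h

- percentages count the solid substrate that a species holds: one target or crystals or isomer of the product counts as two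
- target is meant together with its crystals
- a step written with two of one species runs at k times the square of its concentration and takes two of it each time
- solid, in amounts per volume of the solution: solid substrate, crystals
- at the start none of the solid substrate is in solution
- what has only dissolved of solid substrate counts as not reacted
- the reaction counts as stopped when no species that holds the solid substrate changes by six tenths of a point or more over the second half of the time
- run time (flask): 4.0 h

* the state of affairs at 4.0 h: stopped, and by what, or still going (for what has run out or reacted, a solid counts together with what of it has only dissolved) (forward and back rates have come level / all of the solid substrate has reacted / it is still moving)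
* the target standing at 4.0 h, as a percentage of the solid substrate charged
* the isomer of the product standing at 4.0 h, as a percentage of the solid substrate charged

Starting material approaches its solubility with the time 0.646 min, which describes the filling of the solution and not the dissolving of the whole charge, and this is shorter than the time in which forming target draws a saturated solution down, so while solid is left I take the solution at its solubility, where target forms at

0.126 M⁻¹ s⁻¹ × 20 mM × 20 mM = 3.02 mM min⁻¹.

The first slowing comes at once. Target returns at 1.81 min⁻¹ and goes on to the isomer at 0.65 min⁻¹, and these two together are faster than the isomer's return to target, so target sits in a quasi-steady state and a fraction 0.264 goes on. The starting rate is therefore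

0.264 × 3.02 mM min⁻¹ = 0.798 mM min⁻¹.

The second slowing grows with the isomer itself, which returns at 0.0518 min⁻¹, and a fraction 0.736 of that return gets past the target. The rate therefore decays exponentially with the time

1 / (0.0518 min⁻¹ × 0.736) = 26.2 min.

Integrating that decay gives the saturated ceiling, the isomer a saturated solution can deliver:

0.798 mM min⁻¹ × 26.2 min = 20.9 mM, or 72.1% of the charge.

Over 4.0 h the rate falls by a factor 1.05 × 10⁻⁴, since the decay is shorter than the run. The ceiling plus a saturated solution would need 61.8 mM of substrate, more than the 0.058 M charged, so a third slowing enters as starting material falls, and I expect the isomer below the ceiling.

The forecast says forward and back rates have come level, with 5.03% target and 62.8% isomer, because “the system relaxes on a timescale of about 1,500 s”; my ceiling is higher than its isomer figure.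

The simulation gives forward and back rates have come level, with 5.02% target and 62.8% isomer.

This flask holds 57.5% isomer after 0.800 h and 62.8% after 40.0 h, and its decay time of 26.2 min is shorter than the 4.0 h allowed, with the isomer 9.3 percentage points under the ceiling. In the neighbour flask with 0.023 M of solid substrate the ceiling comes to 182% of the charge, more than that charge holds, and that flask ends with 50.3% isomer and 45.7% starting material.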